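**Retrosynthetic overview**
- Target ⇐ acetate cleavage ⇐ (Z)-vinyl iodide made from a 5-methylene-4-bromobutenolide by iodine monochloride addition and HCl loss.
- 5-Methylene compound ⇐ 5-methyl-4-bromobutenolide by C5 bromination and HBr loss.
- The only ring made, the 4-bromobutenolide, closes once, by bromolactonisation of a 2-(1-acetoxybutyl)penta-2,3-dienoate (C4–Br and ring O in one event).
- Allenoate ⇐ propargyl-to-allenyl shift of an α-propynyl β-hydroxy ester.
- Key C–C bond (carbinol carbon to C3): boron aldol of butanal with (S)-4-benzyl-3-(pent-3-ynoyl)oxazolidin-2-one, which sets the (R)-carbinol.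

Assumption: the epimer mixtures at the allene axis and at C5 that arise on the way are carried on unseparated, because both stereo-elements are erased before the end.

**Route**

Step 1
Reactants: 1 pent-3-yn-1-ol
Product: 3 pent-3-ynoic acid, via pent-3-ynal 2 (not isolated)
Conditions: 2,2,6,6-tetramethylpiperidin-1-oxyl (TEMPO, 10 mol%), PhI(OAc)2 (2.2 equiv), MeCN/H2O 1:1, 0 °C to rt
Reagents that add atoms: water (O)
Why: Oxoammonium (TEMPO/PhI(OAc)2) oxidation carries the primary alcohol through the aldehyde hydrate to the acid under near-neutral conditions that tolerate the skipped alkyne.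

Step 2
Reactants: 3 pent-3-ynoic acid
Product: 4 pent-3-ynoyl chloride
Conditions: (COCl)2 (1.2 equiv), HCONMe2 (cat.), CH2Cl2, 0 °C to rt; concentrate, use crude
Reagents that add atoms: oxalyl chloride (ClC(=O)C(Cl)=O)
Why: Acid chloride formation through the Vilsmeier-type chloroiminium catalyst needs no amine base, which avoids ketene and allene formation from the acidic propargylic CH2.

Step 3
Reactants: 4 pent-3-ynoyl chloride; 5 (S)-4-benzyloxazolidin-2-one
Product: 7 (S)-4-benzyl-3-(pent-3-ynoyl)oxazolidin-2-one, via lithium oxazolidinide 6 (not isolated)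
Conditions: 5, n-BuLi (1.0 equiv), THF, −78 °C; then 4 (1.1 equiv), −78 °C, 30 min; aq. NH4Cl at −78 °C
Reagents that add atoms: none
Why: N-acylation of the lithiated oxazolidinone by the acid chloride at −78 °C is faster than α-deprotonation, so the β,γ-alkyne stays out of conjugation.

Step 4
Reactants: 7 (S)-4-benzyl-3-(pent-3-ynoyl)oxazolidin-2-one; 8 butanal
Product: 11 (S)-4-benzyl-3-[(2S,3R)-3-hydroxy-2-(prop-1-yn-1-yl)hexanoyl]oxazolidin-2-one, via boron enolate 9 (not isolated), via boron aldolate 10 (not isolated)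
Conditions: Bu2BOTf (1.1 equiv), iPr2NEt (1.2 equiv), CH2Cl2, −78 to 0 °C; then 8 (1.3 equiv), −78 to 0 °C; pH 7 phosphate buffer, MeOH, 30% H2O2, 0 °C
Reagents that add atoms: none
Why: Evans boron syn-aldol in which the (Z)-enolate adds to butanal through a Zimmerman–Traxler chair on the enolate face opposite the benzyl group, which sets the carbinol as R (together with 2S, erased later), minor diastereomers being removed by chromatography.

Step 5
Reactants: 11 (S)-4-benzyl-3-[(2S,3R)-3-hydroxy-2-(prop-1-yn-1-yl)hexanoyl]oxazolidin-2-one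
Product: 12 methyl (2S,3R)-3-hydroxy-2-(prop-1-yn-1-yl)hexanoate
Conditions: MeMgBr (1.5 equiv) added to MeOH/CH2Cl2 at 0 °C (gives MeOMgBr), then 11, 0 °C, 1 h; aqueous work-up
Reagents that add atoms: methanol (CO)
Why: Transesterification by bromomagnesium methoxide attacks the chelation-activated exocyclic imide carbonyl selectively, returns auxiliary 5 and does not touch the carbinol.

Step 6
Reactants: 12 methyl (2S,3R)-3-hydroxy-2-(prop-1-yn-1-yl)hexanoate
Product: 13 methyl 2-[(1R)-1-hydroxybutyl]penta-2,3-dienoate (both allene-axis epimers)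
Conditions: Et3N (1.0 equiv), MeCN, rt
Reagents that add atoms: none
Why: Amine-mediated propargyl-to-allenyl prototropic isomerisation moves the unsaturation into conjugation with the ester, deliberately erasing the C2 centre while the (R)-carbinol, which carries no acidic hydrogen, is untouched.

Step 7
Reactants: 13 methyl 2-[(1R)-1-hydroxybutyl]penta-2,3-dienoate
Product: 14 methyl 2-[(1R)-1-acetoxybutyl]penta-2,3-dienoate (both allene-axis epimers)
Conditions: Ac2O (1.5 equiv), pyridine, CH2Cl2, rt
Reagents that add atoms: acetic anhydride (CC(=O)OC(C)=O)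
Why: Pyridine-mediated O-acetylation is safe here because no α-hydrogen is left for β-elimination, and the acetate both stops the hydroxyl from competing in the coming cyclisation and deactivates the adjacent C–H for step 9.

Step 8
Reactants: 14 methyl 2-[(1R)-1-acetoxybutyl]penta-2,3-dienoate
Product: 15 (1R)-1-(4-bromo-5-methyl-2-oxo-2,5-dihydrofuran-3-yl)butyl acetate (both C5 epimers)
Conditions: NBS (1.2 equiv), THF/H2O 4:1, 0 °C to rt, dark
Reagents that add atoms: N-bromosuccinimide (O=C1CCC(=O)N1Br); water (O)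
Why: Electrophilic bromolactonisation of the 2,3-allenoate, in which bromine adds to the central allene carbon, the ester carbonyl oxygen closes the five-membered ring onto the methyl-bearing terminus and water cleaves the resulting methoxyfuranium ion, installs C4–Br and the butenolide at once from both axis epimers.

Step 9
Reactants: 15 (1R)-1-(4-bromo-5-methyl-2-oxo-2,5-dihydrofuran-3-yl)butyl acetate
Product: 16 (1R)-1-(4,5-dibromo-5-methyl-2-oxo-2,5-dihydrofuran-3-yl)butyl acetate (both C5 epimers)
Conditions: NBS (1.05 equiv), 2,2'-azobis(2-methylpropionitrile) (5 mol%), PhCF3, 80 °C, visible light; filter, concentrate, use crude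
Reagents that add atoms: N-bromosuccinimide (O=C1CCC(=O)N1Br)
Why: Wohl–Ziegler radical bromination takes the C5–H, whose radical is α to the ring oxygen and conjugated through C3=C4 to the lactone carbonyl, while the acetate deactivates the side-chain C–H and the absence of base prevents loss of acetate through a dienolate.

Step 10
Reactants: 16 (1R)-1-(4,5-dibromo-5-methyl-2-oxo-2,5-dihydrofuran-3-yl)butyl acetate
Product: 17 (1R)-1-(4-bromo-5-methylidene-2-oxo-2,5-dihydrofuran-3-yl)butyl acetate
Conditions: Et3N (1.5 equiv), CH2Cl2, 0 °C, 30 min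
Reagents that add atoms: none
Why: E2 dehydrobromination of the tertiary α-oxy bromide toward its only β-hydrogens (the methyl group) gives the exocyclic enol lactone and erases the C5 stereocentre.

Step 11
Reactants: 17 (1R)-1-(4-bromo-5-methylidene-2-oxo-2,5-dihydrofuran-3-yl)butyl acetate
Product: 18 (1R)-1-[4-bromo-5-chloro-5-(iodomethyl)-2-oxo-2,5-dihydrofuran-3-yl]butyl acetate (both C5 epimers)
Conditions: ICl (1.0 M in CH2Cl2, 1.1 equiv), CH2Cl2, −78 to 0 °C, dark; use crude
Reagents that add atoms: iodine monochloride (ClI)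
Why: Markovnikov iodochlorination of the enol-ester double bond puts the electrophilic iodine on the terminal CH2 and lets chloride trap the oxygen-stabilised cation at C5, the electron-poor C3=C4 bond being inert.

Step 12
Reactants: 18 (1R)-1-[4-bromo-5-chloro-5-(iodomethyl)-2-oxo-2,5-dihydrofuran-3-yl]butyl acetate
Product: 19 (1R)-1-[(5Z)-4-bromo-5-(iodomethylidene)-2-oxo-2,5-dihydrofuran-3-yl]butyl acetate
Conditions: Et3N (1.5 equiv), CH2Cl2, −20 to 0 °C
Reagents that add atoms: none
Why: Dehydrochlorination (loss of the tertiary α-oxy chloride and one acidified CH2 hydrogen) gives the vinyl iodide with iodine syn to the ring oxygen (Z), the geometry that avoids the C4 bromine, and any E isomer is separated or equilibrated with a crystal of iodine in daylight.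

Step 13
Reactants: 19 (1R)-1-[(5Z)-4-bromo-5-(iodomethylidene)-2-oxo-2,5-dihydrofuran-3-yl]butyl acetate
Product: 20 (5Z)-4-bromo-3-[(1R)-1-hydroxybutyl]-5-(iodomethylidene)furan-2(5H)-one
Conditions: HCl (1.25 M in MeOH), 0 °C to rt, 12–24 h
Reagents that add atoms: none
Why: Acid-catalysed transesterification of the acetate proceeds by acyl–oxygen cleavage, so the (R)-carbinol is retained, and the halogenated enol lactone, which is acid-stable but base-labile, survives.

**Compound list**
1 | pent-3-yn-1-ol | CC#CCCO | starting material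
2 | pent-3-ynal | CC#CCC=O | intermediate
3 | pent-3-ynoic acid | CC#CCC(=O)O | intermediate
4 | pent-3-ynoyl chloride | CC#CCC(=O)Cl | intermediate
5 | (S)-4-benzyloxazolidin-2-one | O=C1OC[C@H](Cc2ccccc2)N1 | starting material
6 | lithium (S)-4-benzyl-2-oxooxazolidin-3-ide | [Li+].O=C1OC[C@H](Cc2ccccc2)[N-]1 | intermediate
7 | (S)-4-benzyl-3-(pent-3-ynoyl)oxazolidin-2-one | CC#CCC(=O)N1[C@@H](Cc2ccccc2)COC1=O | intermediate
8 | butanal | CCCC=O | starting material
9 | (S)-4-benzyl-3-[(1Z)-1-(dibutylboranyloxy)pent-1-en-3-yn-1-yl]oxazolidin-2-one | CC#C/C=C(\OB(CCCC)CCCC)N1[C@@H](Cc2ccccc2)COC1=O | intermediate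
10 | (S)-4-benzyl-3-[(2S,3R)-3-(dibutylboranyloxy)-2-(prop-1-yn-1-yl)hexanoyl]oxazolidin-2-one | CCC[C@@H](OB(CCCC)CCCC)[C@H](C#CC)C(=O)N1[C@@H](Cc2ccccc2)COC1=O | intermediate
11 | (S)-4-benzyl-3-[(2S,3R)-3-hydroxy-2-(prop-1-yn-1-yl)hexanoyl]oxazolidin-2-one | CCC[C@@H](O)[C@H](C#CC)C(=O)N1[C@@H](Cc2ccccc2)COC1=O | intermediate
12 | methyl (2S,3R)-3-hydroxy-2-(prop-1-yn-1-yl)hexanoate | CCC[C@@H](O)[C@H](C#CC)C(=O)OC | intermediate
13 | methyl 2-[(1R)-1-hydroxybutyl]penta-2,3-dienoate (both axis epimers) | CCC[C@@H](O)C(=C=CC)C(=O)OC | intermediate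
14 | methyl 2-[(1R)-1-acetoxybutyl]penta-2,3-dienoate (both axis epimers) | CCC[C@@H](OC(C)=O)C(=C=CC)C(=O)OC | intermediate
15 | (1R)-1-(4-bromo-5-methyl-2-oxo-2,5-dihydrofuran-3-yl)butyl acetate (both C5 epimers) | CCC[C@@H](OC(C)=O)C1=C(Br)C(C)OC1=O | intermediate
16 | (1R)-1-(4,5-dibromo-5-methyl-2-oxo-2,5-dihydrofuran-3-yl)butyl acetate (both C5 epimers) | CCC[C@@H](OC(C)=O)C1=C(Br)C(C)(Br)OC1=O | intermediate
17 | (1R)-1-(4-bromo-5-methylidene-2-oxo-2,5-dihydrofuran-3-yl)butyl acetate | CCC[C@@H](OC(C)=O)C1=C(Br)C(=C)OC1=O | intermediate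
18 | (1R)-1-[4-bromo-5-chloro-5-(iodomethyl)-2-oxo-2,5-dihydrofuran-3-yl]butyl acetate (both C5 epimers) | CCC[C@@H](OC(C)=O)C1=C(Br)C(Cl)(CI)OC1=O | intermediate
19 | (1R)-1-[(5Z)-4-bromo-5-(iodomethylidene)-2-oxo-2,5-dihydrofuran-3-yl]butyl acetate | CCC[C@@H](OC(C)=O)C1=C(Br)/C(=C/I)OC1=O | intermediate
20 | (5Z)-4-bromo-3-[(1R)-1-hydroxybutyl]-5-(iodomethylidene)furan-2(5H)-one | CCC[C@@H](O)C1=C(Br)/C(=C/I)OC1=O | target

**Totals**
Total step count: 13. Longest linear sequence: 13 steps (1 to 20); 5 and 8 are bought.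

**Three steps most likely to fail**

Risk 1 (step 6): the base may cause dehydration or retro-aldol of the β-hydroxy ester instead of the clean alkyne-to-allene shift. The fallback sets out from butanal 8 and comes back at 13; it also bypasses the isomerisation-prone compounds 4 and 7. Commercial methyl pent-2-ynoate (CCC#CC(=O)OC) is deprotonated at C4 with LiN(iPr)2 in THF at −78 °C to lithium 1-methoxypenta-1,2,3-trien-1-olate F1. This adds 8 at C2 (deconjugative aldol, aq. NH4Cl quench) and gives racemic methyl 2-(1-hydroxybutyl)penta-2,3-dienoate F2 directly. Dess–Martin periodinane (NaHCO3, CH2Cl2, 0 °C) gives methyl 2-butanoylpenta-2,3-dienoate F3, used at once. Corey–Bakshi–Shibata reduction with catecholborane and 20 mol% of (S)-1-methyl-3,3-diphenyl-tetrahydro-1H,3H-pyrrolo[1,2-c][1,3,2]oxazaborole in toluene at −78 °C then gives the (R)-alcohol 13, the unsaturated carbon acting as the large group. The reduction of this reactive allenyl ketone is the weak point of the fallback.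

Risk 2 (step 9): the radical bromination must choose C5–H over the acetoxy-bearing side-chain C–H, and over-bromination is possible. The fallback sets out from 13 and comes back at 17. It replaces the radical step by ionic C5 bromination, which needs a dienolate equivalent and therefore a carbinol protecting group that is a poor leaving group. 13 is silylated (TBSOTf, 2,6-lutidine, CH2Cl2, −78 °C) to methyl 2-[(1R)-1-(tert-butyldimethylsilyloxy)butyl]penta-2,3-dienoate F4. NBS in THF/H2O gives 4-bromo-3-[(1R)-1-(tert-butyldimethylsilyloxy)butyl]-5-methylfuran-2(5H)-one F5. Soft enolisation (TBSOTf 1.05 equiv, Et3N, CH2Cl2, −78 °C) gives the silyloxyfuran tert-butyl({4-bromo-3-[(1R)-1-(tert-butyldimethylsilyloxy)butyl]-5-methylfuran-2-yl}oxy)dimethylsilane F6. NBS in THF at −78 °C brominates it at C5 to 4,5-dibromo-3-[(1R)-1-(tert-butyldimethylsilyloxy)butyl]-5-methylfuran-2(5H)-one F7. Et3N eliminates HBr to 4-bromo-3-[(1R)-1-(tert-butyldimethylsilyloxy)butyl]-5-methylidenefuran-2(5H)-one F8. HF·pyridine in THF frees 4-bromo-3-[(1R)-1-hydroxybutyl]-5-methylidenefuran-2(5H)-one F9, and Ac2O/pyridine returns 17.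

Risk 3 (step 12): the amine may take the iodine back off (return to 17) or give an E/Z mixture; the iodochlorination and elimination pair is argued by analogy to the bromine series. The fallback sets out from 18 and comes back at 19. The α-chloro ether 18 is hydrolysed in acetone/H2O at rt to the lactol (1R)-1-[4-bromo-5-hydroxy-5-(iodomethyl)-2-oxo-2,5-dihydrofuran-3-yl]butyl acetate F10. Dehydration with P2O5 in CH2Cl2 at reflux (acid-mediated enol-lactone formation under thermodynamic control, as used for the bromomethylene analogues) gives the Z enol lactone 19.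

**Further compounds**
F1 | step 6 | lithium 1-methoxypenta-1,2,3-trien-1-olate | [Li+].CC=C=C=C([O-])OC
F2 | step 6 | racemic methyl 2-(1-hydroxybutyl)penta-2,3-dienoate | CCCC(O)C(=C=CC)C(=O)OC
F3 | step 6 | methyl 2-butanoylpenta-2,3-dienoate | CCCC(=O)C(=C=CC)C(=O)OC
F4 | step 9 | methyl 2-[(1R)-1-(tert-butyldimethylsilyloxy)butyl]penta-2,3-dienoate | CCC[C@@H](O[Si](C)(C)C(C)(C)C)C(=C=CC)C(=O)OC
F5 | step 9 | 4-bromo-3-[(1R)-1-(tert-butyldimethylsilyloxy)butyl]-5-methylfuran-2(5H)-one | CCC[C@@H](O[Si](C)(C)C(C)(C)C)C1=C(Br)C(C)OC1=O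
F6 | step 9 | tert-butyl({4-bromo-3-[(1R)-1-(tert-butyldimethylsilyloxy)butyl]-5-methylfuran-2-yl}oxy)dimethylsilane | CCC[C@@H](O[Si](C)(C)C(C)(C)C)c1c(Br)c(C)oc1O[Si](C)(C)C(C)(C)C
F7 | step 9 | 4,5-dibromo-3-[(1R)-1-(tert-butyldimethylsilyloxy)butyl]-5-methylfuran-2(5H)-one | CCC[C@@H](O[Si](C)(C)C(C)(C)C)C1=C(Br)C(C)(Br)OC1=O
F8 | step 9 | 4-bromo-3-[(1R)-1-(tert-butyldimethylsilyloxy)butyl]-5-methylidenefuran-2(5H)-one | CCC[C@@H](O[Si](C)(C)C(C)(C)C)C1=C(Br)C(=C)OC1=O
F9 | step 9 | 4-bromo-3-[(1R)-1-hydroxybutyl]-5-methylidenefuran-2(5H)-one | CCC[C@@H](O)C1=C(Br)C(=C)OC1=O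
F10 | step 12 | (1R)-1-[4-bromo-5-hydroxy-5-(iodomethyl)-2-oxo-2,5-dihydrofuran-3-yl]butyl acetate | CCC[C@@H](OC(C)=O)C1=C(Br)C(O)(CI)OC1=O
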